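A small charge of substrate and a large one, stirred under the held gas phase, end up losing target at a like millimolar pace.

all flasks: gas phase 11 mM (held)
- spring: substrate 0.034 M; run made earlier
- winter: substrate 0.075 M; run made earlier
- flask: substrate 0.050 M; time 6.0 h

- spring (time / h: target / %, crystals / %): 0.500: 30, 11; 0.833: 48, 30; 1.33: 61, 50; 2.00: 71, 58; 3.00: 74, 64; 5.00: 64, 57; 8.00: 47, 38
- winter (time / h: target / %, crystals / %): 1.00: 45, 39; 2.00: 72, 65; 3.00: 84, 76; 4.00: 82, 80; 5.00: 82, 77; 6.00: 80, 73; 8.00: 72, 70

(standard deviation of a reading: 1.5 percentage points)

- target is meant together with its crystals
- solid, in amounts per volume of the solution: crystals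
- the numbers in the tables scatter with a standard deviation of 1.5 percentage points
- at the start none of the gas phase is in solution

* the target and crystals together standing at 6.0 h, as a percentage of the substrate charged
* concentration of dissolved gas in solution at 6.0 h, in percent of saturation

From 5.00 h to 8.00 h the spring run falls 1.93 mM h⁻¹, and over the same hours the winter run falls 2.50 mM h⁻¹, with crystals standing in both. Each figure is the difference of two scattered readings, the winter one the more uncertain for its larger charge, so we take the two paces as alike within the scatter. So we freeze dissolved target at its solubility, which makes the loss zero-order.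

How much is missing by the asked time? We carry the shortfall, the millimolar of charge no longer standing as target and crystals. The winter run reads 15.0 mM at 6.00 h. The spring run, extended from 5.00 h at its own pace, gives 14.2 mM. Our flask should therefore stand at 70.0 %.

Does the gas keep up? The winter run's first hour made 33.8 mM h⁻¹ of target, far faster than the late pace, so we reckon dissolved gas at 92.6 % of saturation or higher.

The forecast gives 71 % and 97 %, holding that “the crystals protect the rest”.

The flask gives 71.1 % and 98.8 %.

    gas phase ⇌ dissolved gas, rate k1*(csat - [dissolved gas]) (kL = 0.160 min⁻¹)
    crystals ⇌ target, rate k2*(cs2 - [target]) while solid is left; crystals form when [target] > cs2 (solubility = 4.00 mM, k = 0.150 min⁻¹)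
    dissolved gas + target → over-reacted product (k = 0.480 M⁻¹ min⁻¹)
    substrate + dissolved gas → target (k = 1.90 M⁻¹ min⁻¹)
    target → over-reaction product (k = 0.00420 min⁻¹)

The flask's shortfall is 14.5 mM, close to the carried 15.0 mM. Without the solubility limit the flask holds 8.47 % instead of 71.1 %, and that protection works together with the short time allowed, for at 60.0 h the flask holds 0 %. A neighbour charged with 13.0 mM has less substrate than the shortfall, so we expect its crystals gone. At 6.00 h it stands with crystals at 0 % and target at 11.8 %.

Readings and results stem from a simulated flask for substances that don't exist; noise was put on by code.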